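All runs are simulated from invented constants; the scatter is artificial.

Per molecule of starting complex charged, I asked how far it had got along the exchange ladder when the flask stopped.

common to all: starting complex 37 mM (fed, over 8.0 min)

| flask | incoming ligand | temperature | remark | time |
|---|---|---|---|---|
| beta | 49 mM | −34 °C | run made earlier |  |
| gamma | 63 mM | −20 °C | run made earlier |  |
| theta | 140 mM | −34 °C | run made earlier |  |
| south-west | 40.7 mM |  | at −40 °C until 8.0 min, from then on at −15 °C | 2.0 h |
| south | 120 mM |  | at −40 °C throughout | 2.0 h |

- beta (time / min: complex with two exchanged / %, starting complex / %): 8.00: 9.0, 80.1; 20.0: 29.7, 53.7; 40.0: 35.3, 41.4; 60.0: 37.5, 37.5; 80.0: 38.5, 37.7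
- gamma (time / min: complex with two exchanged / %, starting complex / %): 3.00: 6.1, 26.4; 8.00: 23.7, 54.9; 15.0: 32.5, 35.8; 20.0: 32.3, 31.2; 30.0: 33.3, 28.3
- theta (time / min: complex with two exchanged / %, starting complex / %): 15.0: 39.3, 24.8; 30.0: 26.2, 5.7; 50.0: 15.9, 2.1; 60.0: 10.3, 0.6; 80.0: 6.1, 1.4

(scatter of a reading: 1 percentage point)

- the earlier runs were read with a standard deviation of 1 percentage point
- candidate steps: complex with two exchanged + incoming ligand -> over-reaction product; complex with three exchanged + incoming ligand -> leaving ligand + complex with four exchanged; complex with one exchanged + incoming ligand -> leaving ligand + complex with two exchanged; starting complex + incoming ligand -> leaving ligand + complex with one exchanged; complex with two exchanged + incoming ligand -> leaving ligand + complex with three exchanged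
- percentages count the whole charge, also what has not yet gone in

- the flask that ends with the higher amount of complex with two exchanged, in percent of the starting complex charged, or "neither" when 2 percentage points or less lies between them (south-west / south / neither)
- final complex with two exchanged, as a percentage of the starting complex charged, in south-west
- final complex with two exchanged, as a percentage of the starting complex charged, in south

Every exchange step takes incoming ligand to the first power, so ligand cancels between two forks and a molecule's chances hang on how much starting complex is left. Theta's highest reading of complex with two exchanged, at 15.0 min, stood beside starting complex in the ratio 0.631. I took that reading as the top of the curve, where this complex is made as fast as it is lost. It is made from complex with one exchanged, not straight from starting complex, so I kept this ratio only as a low-side reading of the fork ratio ρ (a selectivity factor): loss of complex with two exchanged against attack on starting complex. With a the fraction of starting complex left, the amount held is (a^ρ − a)/(1 − ρ).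

Beta's tail lay flat, 37.5% then 37.7%, so I took its 49 mM of ligand as used up, at 2.13 ligand per starting complex gone. South-west's 40.7 mM then leaves a = 48.3%, and the curve gives 40.3%.

The second way used no fork. Beta kept 0.291 complex with two exchanged per ligand charged, which on south-west's budget is 32.0%. The first figure stood higher, so I tried the curve on beta itself: it says 44.3% where the reading is 38.5%. The curve cheats by 5.8 percentage points: it counts molecules stranded with one exchanged as already two, and a low-side ratio lifts it as well, so I took this gap as one rough correction for both. Corrected, it gives 34.5%, close to the second way. South's clock I left to the forecast.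

The forecast named south-west, with 30% (26% to 34%) for south-west and 23% (16% to 30%) for south, where “excess ligand overshoots the maximum”.

The flasks gave south-west: 30.8% in south-west, 19.5% in south.

    complex with two exchanged + incoming ligand → over-reaction product (k = 0.499 L mol⁻¹ min⁻¹, Ea = 48.0 kJ mol⁻¹)
    complex with three exchanged + incoming ligand → leaving ligand + complex with four exchanged (k = 0.436 L mol⁻¹ min⁻¹, Ea = 40.0 kJ mol⁻¹)
    complex with one exchanged + incoming ligand → leaving ligand + complex with two exchanged (k = 4.04 L mol⁻¹ min⁻¹, Ea = 40.0 kJ mol⁻¹)
    starting complex + incoming ligand → leaving ligand + complex with one exchanged (k = 0.818 L mol⁻¹ min⁻¹, Ea = 39.0 kJ mol⁻¹)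
    complex with two exchanged + incoming ligand → leaving ligand + complex with three exchanged (k = 0.0639 L mol⁻¹ min⁻¹, Ea = 38.0 kJ mol⁻¹)
    (constants at −40 °C)

At south-west's 46.1% of starting complex the curve gives 41.3%, which covers the 30.8% with two exchanged and the 10.5% with one. South's main loss was the over-reaction path: struck out, south holds 74.7%. In the neighbour with 63 mM of starting complex, 19.8% left puts the curve at 43.9%; that flask held 42.1% with two exchanged and 5.01% with one.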